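**Retrosynthetic overview**
1. Target ⇐ C8 ketone by hydroboration/oxidation of a bridging C7=C8 alkene; acetate from an axial C4′ alcohol.
2. Spiro-oxane ring (last ring) ⇐ C–O closure: 6-endo oxa-Michael addition of a C5 tertiary alcohol to a pendant enone; that alcohol ⇐ Mukaiyama aldol of a six-carbon silyl dienol ether with a bicyclic keto-lactone.
3. 2-Oxabicyclo[2.2.2]octene keto-lactone (second ring) ⇐ transannular C–O bond formation: dehydrogenative lactonisation of a cyclohexa-2,5-diene carboxamide (key step).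
4. Quaternary carbon and absolute configuration ⇐ auxiliary-controlled Birch reduction–methylation of a 2-methoxy-3,5-dimethylbenzamide (the carbocycle comes from the arene).
5. Ring order: carbocycle → lactone bridge (C–O) → oxane (C–O).

Assumptions: acid 1 is a catalogue compound. The (2S)-auxiliary is taken to give the (1R) centre in step 2; if the facial sense is the opposite, the (2R)-amine is used with no other change.

Locants: the core is numbered as 2-oxabicyclo[2.2.2]octane (C1 O-bearing bridgehead, C3 lactone C=O, C4 methyl-bearing bridgehead, C5 ketone/spiro carbon, C6 its CH(CH3) neighbour, C7/C8 third bridge). The oxane ring is primed (C2′ = spiro carbon).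

**Step 1**
Reactants: 1 2-methoxy-3,5-dimethylbenzoic acid; 2 (2S)-2-(methoxymethyl)pyrrolidine
Product: 4 (2-methoxy-3,5-dimethylphenyl)[(2S)-2-(methoxymethyl)pyrrolidin-1-yl]methanone, via acid chloride 3 (not isolated)
Conditions: (COCl)2, DMF (cat.), CH2Cl2, 0 → 23 °C; then 2, Et3N, CH2Cl2, 0 °C
Reagents that add atoms: none
Why: Amide formation through the acid chloride (Schotten–Baumann-type acylation); no stereocentre is formed and the centre of 2 is untouched.

**Step 2**
Reactants: 4 the benzamide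
Product: 6 [(1R)-2-methoxy-1,3,5-trimethylcyclohexa-2,5-dien-1-yl][(2S)-2-(methoxymethyl)pyrrolidin-1-yl]methanone, via potassium amide enolate 5 (not isolated)
Conditions: K (2.2 equiv), t-BuOH (1.0 equiv), NH3 (l)–THF, −78 °C; then MeI, −78 °C
Reagents that add atoms: iodomethane, CI
Why: Schultz-type asymmetric Birch reduction–alkylation: the chelated enolate 5 is methylated on the face away from the methoxymethyl arm, setting quaternary C1 (R), and the methoxy and methyl groups stay on the two remaining double bonds.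

**Step 3**
Reactants: 6 the cyclohexa-2,5-diene amide
Product: 9 (1R,4R,6S)-4,6,7-trimethyl-2-oxabicyclo[2.2.2]oct-7-ene-3,5-dione, via dienyl iminium ether 7 (not isolated), via keto iminium ether 8 (not isolated)
Conditions: DDQ (1.1 equiv), 4 Å MS, CH2Cl2, −40 → 0 °C; then 2 M HCl (aq)–THF, 0 °C
Reagents that add atoms: water, O
Why: Proposed new method: DDQ abstracts hydride from the doubly allylic C4–H of the 1-methoxy-1,4-diene to give a methoxy-pentadienyl (vinylogous oxocarbenium) cation that cannot aromatise because C1 is quaternary, and the amide oxygen captures it across the ring at C4 (the only position giving a six-membered bridge) to form the C–O bond and the bicyclic ring as iminium ether 7; fast acid hydrolysis of the enol ether (C6 protonated from the face away from the cationic bridge, methyl ends syn to the ring oxygen) precedes the slower imidate hydrolysis that gives lactone 9 and returns the auxiliary; the closest known reaction types are iodolactonisation of Birch-derived amides through iminium ethers and DDQ oxidative C–H cleavage/cyclisation of allylic and enol ethers.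

**Step 4**
Reactants: 10 (2E)-2-methylbut-2-enoyl chloride (tigloyl chloride); 11 ethylmagnesium bromide
Product: 12 (4E)-4-methylhex-4-en-3-one
Conditions: Fe(acac)3 (3 mol %), THF, −78 °C
Reagents that add atoms: none
Why: Iron-catalysed acylation of a Grignard reagent by an acid chloride stops at the ketone and keeps the (E)-alkene.

**Step 5**
Reactants: 12 the enone
Product: 13 [(2Z,4E)-4-methylhexa-2,4-dien-3-yl]oxy(trimethyl)silane
Conditions: TMSOTf, Et3N, Et2O, 0 °C
Reagents that add atoms: trimethylsilyl trifluoromethanesulfonate, C[Si](C)(C)OS(=O)(=O)C(F)(F)F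
Why: Soft enolisation/silylation at the only α-CH2 gives the 2-silyloxy diene (silyl enol ether formation); its geometry does not matter because that carbon is equilibrated in step 7.

**Step 6**
Reactants: 9 the bicyclic keto-lactone; 13 the silyl dienol ether
Product: 14 (1R,4R,5R,6S)-5-hydroxy-4,6,7-trimethyl-5-[(2S,4E)-4-methyl-3-oxohex-4-en-2-yl]-2-oxabicyclo[2.2.2]oct-7-en-3-one
Conditions: BF3·OEt2 (1.2 equiv), CH2Cl2, −78 °C; aq NaHCO3
Reagents that add atoms: none
Why: Mukaiyama aldol addition to the BF3-activated C5 ketone from the alkene-bridge face, anti to the adjacent C6 methyl, sets the tertiary carbinol with oxygen syn to the lactone bridge; both C2′ epimers are carried on.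

**Step 7**
Reactants: 14 the hydroxy enone
Product: 15 (1R,4R,5R,6S,3′S,5′R,6′R)-3′,4,5′,6,6′,7-hexamethylspiro[2-oxabicyclo[2.2.2]oct-7-ene-5,2′-oxane]-3,4′-dione
Conditions: (+)-CSA (20 mol %), 4 Å MS, ClCH2CH2Cl, 23 → 40 °C
Reagents that add atoms: none
Why: Acid-catalysed 6-endo-trig oxa-Michael addition forms the ring C–O bond through a chair with the quaternary C4 equatorial on the spiro carbon and the new C6′ methyl equatorial, and C3′ and C5′ equilibrate through the enol to the all-equatorial trimethyl ketone.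

**Step 8**
Reactants: 15 the spiro ketone
Product: 16 (1R,4R,5S,6S,3′R,4′R,5′S,6′R)-4′-hydroxy-3′,4,5′,6,6′,7-hexamethylspiro[2-oxabicyclo[2.2.2]oct-7-ene-5,2′-oxan]-3-one
Conditions: LiBH(s-Bu)3, THF, −78 → −40 °C; H2O
Reagents that add atoms: none
Why: Bulky trialkylborohydride reduction from the equatorial direction between the two equatorial α-methyls gives the axial alcohol; lactone and alkene are untouched at low temperature.

**Step 9**
Reactants: 16 the axial alcohol
Product: 17 (1R,4R,5S,6S,3′R,4′R,5′R,6′R)-3′,4,5′,6,6′,7-hexamethyl-3-oxospiro[2-oxabicyclo[2.2.2]oct-7-ene-5,2′-oxan]-4′-yl acetate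
Conditions: Ac2O, DMAP (cat.), Et3N, CH2Cl2, 23 °C
Reagents that add atoms: acetic anhydride, CC(=O)OC(C)=O
Why: DMAP-catalysed acylation of the hindered axial alcohol with retention.

**Step 10**
Reactants: 17 the alkene acetate
Product: 19 (1S,4R,5S,6S,7R,8R,3′R,4′R,5′R,6′R)-8-hydroxy-3′,4,5′,6,6′,7-hexamethyl-3-oxospiro[2-oxabicyclo[2.2.2]octane-5,2′-oxan]-4′-yl acetate, via alkylborane 18 (not isolated)
Conditions: BH3·THF (1.2 equiv), THF, 0 °C; then 30 % H2O2, pH 8 buffer, 0 → 23 °C
Reagents that add atoms: hydrogen peroxide, OO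
Why: Brown hydroboration–oxidation: syn addition with boron on the less substituted C8 from the alkene face turned to the lactone (the other face is blocked by the spiro ring) puts C7–H syn to the lactone and the C7 methyl toward the spiro bridge, and oxidation proceeds with retention.

**Step 11**
Reactants: 19 the C8 alcohol
Product: 20 (1R,4S,5S,6S,7S,3′R,4′R,5′R,6′R)-3′,4,5′,6,6′,7-hexamethyl-3,8-dioxospiro[2-oxabicyclo[2.2.2]octane-5,2′-oxan]-4′-yl acetate (CNP0257416.1)
Conditions: Dess–Martin periodinane, pyridine, CH2Cl2, 0 → 23 °C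
Reagents that add atoms: none
Why: Dess–Martin oxidation under buffered non-basic conditions gives the C8 ketone without epimerising C7 or causing β-elimination of the lactone oxygen.

**Compound list**
1 | 2-methoxy-3,5-dimethylbenzoic acid | COc1c(C)cc(C)cc1C(=O)O | starting material
2 | (2S)-2-(methoxymethyl)pyrrolidine | COC[C@@H]1CCCN1 | starting material
3 | 2-methoxy-3,5-dimethylbenzoyl chloride | COc1c(C)cc(C)cc1C(=O)Cl | intermediate
4 | (2-methoxy-3,5-dimethylphenyl)[(2S)-2-(methoxymethyl)pyrrolidin-1-yl]methanone | COc1c(C)cc(C)cc1C(=O)N1CCC[C@H]1COC | intermediate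
5 | potassium (Z)-enolate of the 1,4-dihydrobenzamide (enolate O syn to the ring methoxy) | [K+].[O-]/C(N1CCC[C@H]1COC)=C1/C=C(C)CC(C)=C1OC | intermediate
6 | [(1R)-2-methoxy-1,3,5-trimethylcyclohexa-2,5-dien-1-yl][(2S)-2-(methoxymethyl)pyrrolidin-1-yl]methanone | COC1=C(C)CC(C)=C[C@@]1(C)C(=O)N1CCC[C@H]1COC | intermediate
7 | (2S)-1-[(1S,4R)-5-methoxy-4,6,7-trimethyl-2-oxabicyclo[2.2.2]octa-5,7-dien-3-ylidene]-2-(methoxymethyl)pyrrolidin-1-ium 2,3-dichloro-5,6-dicyano-4-hydroxyphenolate | COC1=C(C)[C@H]2OC(=[N+]3CCC[C@H]3COC)[C@]1(C)C=C2C.[O-]c1c(Cl)c(Cl)c(O)c(C#N)c1C#N | intermediate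
8 | (2S)-1-[(1R,4S,6S)-4,6,7-trimethyl-5-oxo-2-oxabicyclo[2.2.2]oct-7-en-3-ylidene]-2-(methoxymethyl)pyrrolidin-1-ium chloride | C[C@H]1[C@H]2OC(=[N+]3CCC[C@H]3COC)[C@@](C)(C1=O)C=C2C.[Cl-] | intermediate
9 | (1R,4R,6S)-4,6,7-trimethyl-2-oxabicyclo[2.2.2]oct-7-ene-3,5-dione (6-methyl syn to the lactone oxygen) | C[C@H]1[C@H]2OC(=O)[C@@](C)(C1=O)C=C2C | intermediate
10 | (2E)-2-methylbut-2-enoyl chloride | C/C=C(\C)C(=O)Cl | starting material
11 | ethylmagnesium bromide | CC[Mg]Br | starting material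
12 | (4E)-4-methylhex-4-en-3-one | C/C=C(\C)C(=O)CC | intermediate
13 | [(2Z,4E)-4-methylhexa-2,4-dien-3-yl]oxy(trimethyl)silane | C/C=C(O[Si](C)(C)C)/C(C)=C/C | intermediate
14 | (1R,4R,5R,6S)-5-hydroxy-4,6,7-trimethyl-5-[(2S,4E)-4-methyl-3-oxohex-4-en-2-yl]-2-oxabicyclo[2.2.2]oct-7-en-3-one (C2′ epimer shown; both are used) | C/C=C(\C)C(=O)[C@@H](C)[C@]1(O)[C@@H](C)[C@H]2OC(=O)[C@]1(C)C=C2C | intermediate
15 | (1R,4R,5R,6S,3′S,5′R,6′R)-3′,4,5′,6,6′,7-hexamethylspiro[2-oxabicyclo[2.2.2]oct-7-ene-5,2′-oxane]-3,4′-dione | O=C1[C@H](C)[C@@H](C)O[C@@]2([C@@H]1C)[C@@H](C)[C@H]1OC(=O)[C@]2(C)C=C1C | intermediate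
16 | (1R,4R,5S,6S,3′R,4′R,5′S,6′R)-4′-hydroxy-3′,4,5′,6,6′,7-hexamethylspiro[2-oxabicyclo[2.2.2]oct-7-ene-5,2′-oxan]-3-one (axial OH) | O[C@@H]1[C@H](C)[C@@H](C)O[C@@]2([C@@H]1C)[C@@H](C)[C@H]1OC(=O)[C@]2(C)C=C1C | intermediate
17 | (1R,4R,5S,6S,3′R,4′R,5′R,6′R)-3′,4,5′,6,6′,7-hexamethyl-3-oxospiro[2-oxabicyclo[2.2.2]oct-7-ene-5,2′-oxan]-4′-yl acetate | CC(=O)O[C@@H]1[C@H](C)[C@@H](C)O[C@@]2([C@@H]1C)[C@@H](C)[C@H]1OC(=O)[C@]2(C)C=C1C | intermediate
18 | C8 alkylborane of 17 (boron and C7–H syn to the lactone bridge) | CC(=O)O[C@@H]1[C@H](C)[C@@H](C)O[C@@]2([C@@H]1C)[C@@H](C)[C@H]1OC(=O)[C@]2(C)[C@H](B)[C@H]1C | intermediate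
19 | (1S,4R,5S,6S,7R,8R,3′R,4′R,5′R,6′R)-8-hydroxy-3′,4,5′,6,6′,7-hexamethyl-3-oxospiro[2-oxabicyclo[2.2.2]octane-5,2′-oxan]-4′-yl acetate | CC(=O)O[C@@H]1[C@H](C)[C@@H](C)O[C@@]2([C@@H]1C)[C@@H](C)[C@H]1OC(=O)[C@]2(C)[C@H](O)[C@H]1C | intermediate
20 | (1R,4S,5S,6S,7S,3′R,4′R,5′R,6′R)-3′,4,5′,6,6′,7-hexamethyl-3,8-dioxospiro[2-oxabicyclo[2.2.2]octane-5,2′-oxan]-4′-yl acetate | CC(=O)O[C@@H]1[C@H](C)[C@@H](C)O[C@@]2([C@@H]1C)[C@@H](C)[C@H]1OC(=O)[C@]2(C)C(=O)[C@H]1C | target

**Step count**
Total: 11 steps. Longest linear sequence: 9 steps (1, 2, 3, 6, 7, 8, 9, 10, 11).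

**Three steps most likely to fail**

Step 3 (the proposed new reaction). Risks: acyl migration or loss from the cation (dienone–phenol-type aromatisation), or imidate hydrolysis before enol ether hydrolysis, which would give a bicyclic diene lactone that loses CO2. The C6 configuration depends on face-selective protonation; if a C6 epimer forms it is separated before step 6, since base cannot be used on 9. Fallback with known chemistry, from 6 back to 9: oxidation of the doubly allylic CH2 of 6 with pyridinium dichromate ((C5H5NH)2Cr2O7) and t-BuOOH gives the cross-conjugated 2,5-dienone amide F1. Luche reduction (NaBH4, CeCl3·7H2O, MeOH, −78 °C) gives the bis-allylic dienol amide F2. In 2 M HCl–THF at 0 °C this vinylogous hemiacetal ionises (Stork–Danheiser-type), the amide oxygen traps the cation as the dienyl iminium ether chloride F3, and hydrolysis then runs through 8 to 9.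

Step 6. Risk: the ketone of 9 is flanked by a quaternary and a tertiary carbon, so the Mukaiyama addition may be slow or poorly face-selective. Fallback, from 13 and 9 back to 14: NBS (THF, 0 °C) converts 13 into (4E)-2-bromo-4-methylhex-4-en-3-one F4. Activated Zn in THF gives the bromozinc enolate F5, which adds to 9 in a Reformatsky reaction (neutral, cyclic zinc-chelate transition state) to give 14 after work-up.

Step 7. Risks: the tertiary alcohol may add sluggishly, or the C6′ configuration may come out wrong. Fallback, from 14 back to 15: PdCl2(MeCN)2 (10 mol %) with p-benzoquinone in THF effects Wacker-type oxidative 6-endo cyclisation to the 2,3-dihydro-4H-pyran-4-one F6. Conjugate reduction with LiBH(s-Bu)3 (1.0 equiv, −78 °C), hydride arriving on the face of the CH(CH3) bridge carbon, gives the lithium enolate F7. Protonation and enol equilibration at C5′ give 15.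

**Further compounds**
F1 | step 3 | [(1R)-2-methoxy-1,3,5-trimethyl-4-oxocyclohexa-2,5-dien-1-yl][(2S)-2-(methoxymethyl)pyrrolidin-1-yl]methanone | COC1=C(C)C(=O)C(C)=C[C@@]1(C)C(=O)N1CCC[C@H]1COC
F2 | step 3 | [(1R)-4-hydroxy-2-methoxy-1,3,5-trimethylcyclohexa-2,5-dien-1-yl][(2S)-2-(methoxymethyl)pyrrolidin-1-yl]methanone (C4 epimer with OH cis to the amide shown; either epimer ionises) | COC1=C(C)[C@@H](O)C(C)=C[C@@]1(C)C(=O)N1CCC[C@H]1COC
F3 | step 3 | (2S)-1-[(1S,4R)-5-methoxy-4,6,7-trimethyl-2-oxabicyclo[2.2.2]octa-5,7-dien-3-ylidene]-2-(methoxymethyl)pyrrolidin-1-ium chloride | COC1=C(C)[C@H]2OC(=[N+]3CCC[C@H]3COC)[C@]1(C)C=C2C.[Cl-]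
F4 | step 6 | (4E)-2-bromo-4-methylhex-4-en-3-one (racemic) | C/C=C(\C)C(=O)C(C)Br
F5 | step 6 | bromozinc (2Z,4E)-4-methylhexa-2,4-dien-3-olate | C/C=C(O[Zn]Br)/C(C)=C/C
F6 | step 7 | (1R,4R,5R,6S,3′S)-3′,4,5′,6,6′,7-hexamethylspiro[2-oxabicyclo[2.2.2]oct-7-ene-5,2′-[2H]pyran]-3,4′(3′H)-dione | O=C1C(C)=C(C)O[C@@]2([C@@H]1C)[C@@H](C)[C@H]1OC(=O)[C@]2(C)C=C1C
F7 | step 7 | lithium enolate (C4′–O, C4′=C5′) of 15 | [Li+].[O-]C1=C(C)[C@@H](C)O[C@@]2([C@@H]1C)[C@@H](C)[C@H]1OC(=O)[C@]2(C)C=C1C
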